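The spirocyclopentanol is made by a formal [3+2] annulation. In spiro[4.5]decane numbering (C1 carbinol, C2 side-chain carbon, C5 spiro centre, C6 the later hydroxypropyl carbon), a ketone at C6 makes C1–C5–C6 an aldol array and C3/C4 the two β-carbons of a C1,C6-dicarbonyl. The key step joins these like-polarity carbons and closes the cyclopentane ring at once: a zinc homoenolate, released from an enantiopure 2-substituted cyclopropanol (C1–C3), adds to the exocyclic methylene of a 3-silyloxy-3-methyl-2-methylenecyclohexanone (C4, C5–C10), and the zinc enolate captures the unmasked aldehyde, forming C3–C4 and C1–C5. The C6 ketone then delivers the chain-bearing carbon and the enal; the triene is attached by Stille coupling.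

Key step: step 8

Numbering: spirocyclic compounds are numbered as spiro[4.5]decanes: C1 carbinol carbon, C2 side-chain carbon, C3, C4, C5 spiro carbon, C6 hydroxypropyl carbon, C7 propanal-ylidene carbon, C8, C9, C10 methyl carbinol.
Assumption: in step 1 the ligand antipode that delivers the S alcohol is used, and in step 5 the cyclopropanation is taken to run syn to the zinc alkoxide.

Step 1
Reactants: 1 2-methylcyclohex-2-en-1-one
Product: 2 (1S)-1,2-dimethylcyclohex-2-en-1-ol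
Conditions: Me2Zn, Ti(OiPr)4, trans-1,2-bis(hydroxycamphorsulfonylamino)cyclohexane ligand (10 mol %), toluene, rt; aq. NH4Cl
Reagents that add atoms: dimethylzinc, C[Zn]C
Why: Catalytic asymmetric 1,2-addition of a dialkylzinc to a 2-substituted cyclic enone under titanium–bis(sulfonamide) diol control; the ligand shields one carbonyl face so that methyl should add to give the S tertiary allylic alcohol, the later C10 centre.

Step 2
Reactants: 2 (1S)-1,2-dimethylcyclohex-2-en-1-ol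
Product: 3 triethyl{[(1S)-1,2-dimethylcyclohex-2-en-1-yl]oxy}silane
Conditions: Et3SiOTf, 2,6-lutidine, CH2Cl2, −78 → 0 °C
Reagents that add atoms: triethylsilyl trifluoromethanesulfonate, CC[Si](CC)(CC)OS(=O)(=O)C(F)(F)F
Why: Silylation of a hindered tertiary alcohol with a silyl triflate; it removes a chelating hydroxyl from the key step and enlarges the quaternary allylic centre for step 3, and no stereocentre is touched.

Step 3
Reactants: 3 triethyl{[(1S)-1,2-dimethylcyclohex-2-en-1-yl]oxy}silane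
Product: 5 (3S)-3-methyl-2-methylidene-3-(triethylsilyloxy)cyclohexan-1-one, via allylic hydroperoxide 4 (not isolated)
Conditions: O2, tetraphenylporphyrin (cat.), visible light, CH2Cl2, 0 °C; then Ac2O, pyridine, DMAP (cat.), 0 °C → rt
Reagents that add atoms: dioxygen, O=O
Why: Schenck ene reaction of singlet oxygen followed by Kornblum–DeLaMare dehydration; oxygen should add at the ring CH end remote from the quaternary silyloxy carbon with hydrogen abstraction from the methyl group geminal to that bulky centre, which puts the ketone at C1 and the exocyclic methylene at C2 and leaves C3 untouched.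

Step 4
Reactants: 6 (2R)-but-3-yn-2-ol
Product: 7 (2R,3E)-4-(4,4,5,5-tetramethyl-1,3,2-dioxaborolan-2-yl)but-3-en-2-ol
Conditions: B2pin2, CuCl (5 mol %), Xantphos (5 mol %), NaOtBu (10 mol %), MeOH, THF, rt
Reagents that add atoms: bis(pinacolato)diboron, CC1(C)OB(OC1(C)C)B1OC(C)(C)C(C)(C)O1
Why: Copper-catalysed syn-borylcupration of the terminal alkyne and protonation by methanol (formal anti-Markovnikov hydroboration) should give the E-alkenylboronate without touching the carbinol centre.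

Step 5
Reactants: 7 (2R,3E)-4-(4,4,5,5-tetramethyl-1,3,2-dioxaborolan-2-yl)but-3-en-2-ol
Product: 8 (1R)-1-[(1R,2R)-2-(4,4,5,5-tetramethyl-1,3,2-dioxaborolan-2-yl)cyclopropyl]ethan-1-ol
Conditions: Et2Zn, CH2I2, CH2Cl2, −10 → 0 °C; aq. NH4Cl
Reagents that add atoms: diiodomethane, ICI
Why: Hydroxyl-directed Simmons–Smith cyclopropanation; the zinc alkoxide delivers CH2 to the alkene face syn to oxygen in the conformer whose carbinol hydrogen eclipses the double bond, which sets the ring carbon that becomes C2, and the E alkene gives the trans cyclopropane.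

Step 6
Reactants: 8 (1R)-1-[(1R,2R)-2-(4,4,5,5-tetramethyl-1,3,2-dioxaborolan-2-yl)cyclopropyl]ethan-1-ol
Product: 9 2-{(1R,2R)-2-[(1R)-1-(benzyloxy)ethyl]cyclopropyl}-4,4,5,5-tetramethyl-1,3,2-dioxaborolane
Conditions: NaH, BnBr, Bu4NI (cat.), THF, 0 °C → rt
Reagents that add atoms: benzyl bromide, BrCc1ccccc1
Why: Williamson etherification; the benzyl ether is a non-stabilising, zinc-chelating group for step 8 and is removed without an extra step in step 12.

Step 7
Reactants: 9 2-{(1R,2R)-2-[(1R)-1-(benzyloxy)ethyl]cyclopropyl}-4,4,5,5-tetramethyl-1,3,2-dioxaborolane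
Product: 10 (1R,2R)-2-[(1R)-1-(benzyloxy)ethyl]cyclopropan-1-ol
Conditions: NaBO3·4H2O, THF–H2O, rt
Reagents that add atoms: sodium perborate, [Na+].[O-]OB=O
Why: Oxidation of the cyclopropyl C–B bond with retention of configuration; near-neutral perborate avoids base-induced opening of the secondary cyclopropanol.

Step 8
Reactants: 5 (3S)-3-methyl-2-methylidene-3-(triethylsilyloxy)cyclohexan-1-one; 10 (1R,2R)-2-[(1R)-1-(benzyloxy)ethyl]cyclopropan-1-ol
Product: 13 (1R,2R,5S,10S)-2-[(1R)-1-(benzyloxy)ethyl]-1-hydroxy-10-methyl-10-(triethylsilyloxy)spiro[4.5]decan-6-one, via zinc homoenolate 11 (not isolated), via zinc enolate 12 (not isolated)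
Conditions: Et2Zn (1.2 equiv), 2,2′-bipyridine (20 mol %), THF–DMSO, 0 → 25 °C; aq. NH4Cl
Reagents that add atoms: none
Why: Proposed new method: Et2Zn turns 10 into its zinc cyclopropoxide, which opens at the less substituted ring bond to the β-zincio aldehyde 11 (a homoenolate, reversing the polarity of the aldehyde β-carbon); 11 adds in conjugate fashion to the exocyclic methylene of 5 (bond C3–C4) and the zinc enolate 12 adds to the freed aldehyde (bond C1–C5). The closest known reaction type is the zinc-mediated conjugate addition of cyclopropanol-derived ketone homoenolates to enones, extended here to a secondary cyclopropanol so that the enolate is trapped at once by an aldehyde. The cyclopentane ring closes by a 5-(enolexo)-exo-trig aldol addition. C1 is set by a closed transition state in which one zinc binds the enolate oxygen, the aldehyde oxygen and the benzyloxy oxygen, which places O1 cis to the C6 carbonyl and cis to the C2 substituent; C5 follows from the same chelate and from attack anti to the pseudoaxial C10 methyl group; C2 is carried over unchanged from 10. The step needs ring opening toward the unsubstituted CH2 (secured by the non-stabilising alkyl group on the other ring carbon) and aldol capture that is faster than protonation of the enolate or loss of the β-silyloxy group (secured by aprotic, stoichiometric zinc conditions and the five-membered closure).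

Step 9
Reactants: 13 (1R,2R,5S,10S)-2-[(1R)-1-(benzyloxy)ethyl]-1-hydroxy-10-methyl-10-(triethylsilyloxy)spiro[4.5]decan-6-one
Product: 14 (1R,2S,5S,10S)-2-[(1R)-1-(benzyloxy)ethyl]-10-methyl-1,10-bis(triethylsilyloxy)spiro[4.5]decan-6-one
Conditions: Et3SiOTf, 2,6-lutidine, CH2Cl2, −78 °C
Reagents that add atoms: triethylsilyl trifluoromethanesulfonate, CC[Si](CC)(CC)OS(=O)(=O)C(F)(F)F
Why: Silylation of the aldol hydroxyl blocks retro-aldol cleavage at the quaternary C5 in the basic steps that follow.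

Step 10
Reactants: 14 (1R,2S,5S,10S)-2-[(1R)-1-(benzyloxy)ethyl]-10-methyl-1,10-bis(triethylsilyloxy)spiro[4.5]decan-6-one
Product: 15 (1R,2S,5S,10S)-2-[(1R)-1-(benzyloxy)ethyl]-7-[1-(dimethylamino)ethylidene]-10-methyl-1,10-bis(triethylsilyloxy)spiro[4.5]decan-6-one
Conditions: MeC(OMe)2NMe2, toluene, 110 °C
Reagents that add atoms: N,N-dimethylacetamide dimethyl acetal, COC(C)(OC)N(C)C
Why: Condensation of the amide acetal at C7, the only enolisable α-position of the C6 ketone, should give the vinylogous amide that carries the later propanal carbons C(CH3)–N.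

Step 11
Reactants: 15 (1R,2S,5S,10S)-2-[(1R)-1-(benzyloxy)ethyl]-7-[1-(dimethylamino)ethylidene]-10-methyl-1,10-bis(triethylsilyloxy)spiro[4.5]decan-6-one
Product: 17 1-{(1R,2S,5S,10S)-2-[(1R)-1-(benzyloxy)ethyl]-6-[3-(tert-butyldimethylsilyloxy)propyl]-10-methyl-1,10-bis(triethylsilyloxy)spiro[4.5]dec-6-en-7-yl}ethan-1-one, via carbinol adduct 16 (not isolated)
Conditions: TBSO(CH2)3I, t-BuLi, Et2O, −78 °C; CeCl3, THF, −78 °C; then 15; then aq. citric acid, 0 °C → rt
Reagents that add atoms: tert-butyl(3-iodopropoxy)dimethylsilane, CC(C)(C)[Si](C)(C)OCCCI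
Why: Alkylative carbonyl transposition of a vinylogous amide (Stork–Danheiser type): 1,2-addition of the organocerium reagent at C6, then acid-promoted loss of the C6 oxygen through the conjugated iminium ion and hydrolysis should give the tetrasubstituted enone.

Step 12
Reactants: 17 1-{(1R,2S,5S,10S)-2-[(1R)-1-(benzyloxy)ethyl]-6-[3-(tert-butyldimethylsilyloxy)propyl]-10-methyl-1,10-bis(triethylsilyloxy)spiro[4.5]dec-6-en-7-yl}ethan-1-one
Product: 19 (1Z)-1-{(1R,2S,5S,6R,10S)-6-[3-(tert-butyldimethylsilyloxy)propyl]-2-[(1R)-1-hydroxyethyl]-10-methyl-1,10-bis(triethylsilyloxy)spiro[4.5]decan-7-ylidene}ethyl trifluoromethanesulfonate, via lithium enolate 18 (not isolated)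
Conditions: Li, NH3(l), THF, t-BuOH (1 equiv), −78 °C; isoprene; NH3 removed; PhNTf2, THF, −78 → 0 °C; aq. NH4Cl
Reagents that add atoms: N-phenylbis(trifluoromethanesulfonimide), O=S(=O)(N(c1ccccc1)S(=O)(=O)C(F)(F)F)C(F)(F)F
Why: Birch-type dissolving-metal reduction of the s-cis enone with O-triflation of the enolate; the β-carbanion at C6 should be protonated on the face syn to C4 (anti to the silyloxy-bearing C1), the enolate keeps oxygen cis to C6 and is trapped with retention, and the benzyl ether is cleaved in the same operation while its alkoxide is left untouched by PhNTf2 at low temperature.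

Step 13
Reactants: 19 (1Z)-1-{(1R,2S,5S,6R,10S)-6-[3-(tert-butyldimethylsilyloxy)propyl]-2-[(1R)-1-hydroxyethyl]-10-methyl-1,10-bis(triethylsilyloxy)spiro[4.5]decan-7-ylidene}ethyl trifluoromethanesulfonate
Product: 20 (2Z)-2-{(1R,2S,5S,6R,10S)-6-[3-(tert-butyldimethylsilyloxy)propyl]-2-[(1R)-1-hydroxyethyl]-10-methyl-1,10-bis(triethylsilyloxy)spiro[4.5]decan-7-ylidene}propan-1-ol
Conditions: Bu3SnCH2OH, Pd(PPh3)4 (10 mol %), LiCl, dioxane, 95 °C
Reagents that add atoms: (tributylstannyl)methanol, CCCC[Sn](CCCC)(CCCC)CO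
Why: Stille coupling of the enol triflate proceeds with retention of alkene geometry and should place the hydroxymethyl carbon, the later formyl carbon, cis to C6 without any acid.

Step 14
Reactants: 20 (2Z)-2-{(1R,2S,5S,6R,10S)-6-[3-(tert-butyldimethylsilyloxy)propyl]-2-[(1R)-1-hydroxyethyl]-10-methyl-1,10-bis(triethylsilyloxy)spiro[4.5]decan-7-ylidene}propan-1-ol
Product: 21 (1R)-1-{(1R,2S,5S,6R,10S)-6-[3-(tert-butyldimethylsilyloxy)propyl]-7-[(2Z)-1-(tert-butyldimethylsilyloxy)propan-2-ylidene]-10-methyl-1,10-bis(triethylsilyloxy)spiro[4.5]decan-2-yl}ethan-1-ol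
Conditions: TBSCl, imidazole, CH2Cl2, 0 °C
Reagents that add atoms: tert-butyldimethylsilyl chloride, CC(C)(C)[Si](C)(C)Cl
Why: Selective silylation of the primary allylic alcohol over the hindered secondary alcohol keeps the enal masked at the alcohol level through the basic steps.

Step 15
Reactants: 21 (1R)-1-{(1R,2S,5S,6R,10S)-6-[3-(tert-butyldimethylsilyloxy)propyl]-7-[(2Z)-1-(tert-butyldimethylsilyloxy)propan-2-ylidene]-10-methyl-1,10-bis(triethylsilyloxy)spiro[4.5]decan-2-yl}ethan-1-ol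
Product: 22 1-{(1R,2R,5S,6R,10S)-6-[3-(tert-butyldimethylsilyloxy)propyl]-7-[(2Z)-1-(tert-butyldimethylsilyloxy)propan-2-ylidene]-10-methyl-1,10-bis(triethylsilyloxy)spiro[4.5]decan-2-yl}ethan-1-one
Conditions: Dess–Martin periodinane, NaHCO3, CH2Cl2, rt
Reagents that add atoms: none
Why: Dess–Martin oxidation of the secondary alcohol to the methyl ketone; buffering keeps the now enolisable C2 from epimerising.

Step 16
Reactants: 22 1-{(1R,2R,5S,6R,10S)-6-[3-(tert-butyldimethylsilyloxy)propyl]-7-[(2Z)-1-(tert-butyldimethylsilyloxy)propan-2-ylidene]-10-methyl-1,10-bis(triethylsilyloxy)spiro[4.5]decan-2-yl}ethan-1-one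
Product: 23 1-{(1R,2R,5S,6R,10S)-6-[3-(tert-butyldimethylsilyloxy)propyl]-7-[(2Z)-1-(tert-butyldimethylsilyloxy)propan-2-ylidene]-10-methyl-1,10-bis(triethylsilyloxy)spiro[4.5]decan-2-yl}ethenyl trifluoromethanesulfonate
Conditions: KN(SiMe3)2, PhNTf2, THF, −78 °C
Reagents that add atoms: N-phenylbis(trifluoromethanesulfonimide), O=S(=O)(N(c1ccccc1)S(=O)(=O)C(F)(F)F)C(F)(F)F
Why: Kinetic deprotonation of the methyl group and O-triflation should give the 1,1-disubstituted enol triflate; the low temperature avoids enolisation toward C2, which would epimerise it or expel the C1 silyloxy group.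

Step 17
Reactants: 24 prop-2-yn-1-ol
Product: 26 (2Z)-3-iodo-2-(4-methylpent-3-en-1-yl)prop-2-en-1-ol, via alkenylmagnesium alkoxide 25 (not isolated)
Conditions: (CH3)2C=CHCH2CH2MgBr (3 equiv), CuI (10 mol %), Et2O–THF, −10 °C → rt; then I2, THF, −40 °C
Reagents that add atoms: (4-methylpent-3-en-1-yl)magnesium bromide, CC(C)=CCC[Mg]Br; iodine, II
Why: Copper-catalysed anti-carbomagnesiation of the propargylic alkoxide; the chelated five-membered alkenylmagnesium places the alkyl group on the inner carbon trans to magnesium and iodinolysis with retention should give the Z iodide.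

Step 18
Reactants: 26 (2Z)-3-iodo-2-(4-methylpent-3-en-1-yl)prop-2-en-1-ol
Product: 27 (2Z)-3-iodo-2-(4-methylpent-3-en-1-yl)prop-2-en-1-yl acetate
Conditions: Ac2O, pyridine, DMAP (cat.), CH2Cl2, 0 °C
Reagents that add atoms: acetic anhydride, CC(=O)OC(C)=O
Why: Acylation of the primary allylic alcohol installs the acetate of the target before any coupling.

Step 19
Reactants: 27 (2Z)-3-iodo-2-(4-methylpent-3-en-1-yl)prop-2-en-1-yl acetate
Product: 28 (2Z,4E)-2-(4-methylpent-3-en-1-yl)-5-(tributylstannyl)penta-2,4-dien-1-yl acetate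
Conditions: (E)-Bu3SnCH=CHSnBu3 (2.5 equiv), PdCl2(MeCN)2 (5 mol %), DMF, rt
Reagents that add atoms: (E)-1,2-bis(tributylstannyl)ethene, CCCC[Sn](CCCC)(CCCC)/C=C/[Sn](CCCC)(CCCC)CCCC
Why: Stille mono-coupling of the vinyl iodide with the excess bis-stannane proceeds with retention at both partners and should give the 2Z,4E dienylstannane.

Step 20
Reactants: 23 1-{(1R,2R,5S,6R,10S)-6-[3-(tert-butyldimethylsilyloxy)propyl]-7-[(2Z)-1-(tert-butyldimethylsilyloxy)propan-2-ylidene]-10-methyl-1,10-bis(triethylsilyloxy)spiro[4.5]decan-2-yl}ethenyl trifluoromethanesulfonate; 28 (2Z,4E)-2-(4-methylpent-3-en-1-yl)-5-(tributylstannyl)penta-2,4-dien-1-yl acetate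
Product: 29 (2Z,4E)-6-{(1R,2S,5S,6R,10S)-6-[3-(tert-butyldimethylsilyloxy)propyl]-7-[(2Z)-1-(tert-butyldimethylsilyloxy)propan-2-ylidene]-10-methyl-1,10-bis(triethylsilyloxy)spiro[4.5]decan-2-yl}-2-(4-methylpent-3-en-1-yl)hepta-2,4,6-trien-1-yl acetate
Conditions: Pd2(dba)3 (5 mol %), AsPh3 (40 mol %), LiCl, NMP, rt → 40 °C
Reagents that add atoms: none
Why: Stille coupling of the vinyl triflate with the dienylstannane joins the two halves with retention of all alkene geometries under neutral conditions that the allylic acetate should survive.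

Step 21
Reactants: 29 (2Z,4E)-6-{(1R,2S,5S,6R,10S)-6-[3-(tert-butyldimethylsilyloxy)propyl]-7-[(2Z)-1-(tert-butyldimethylsilyloxy)propan-2-ylidene]-10-methyl-1,10-bis(triethylsilyloxy)spiro[4.5]decan-2-yl}-2-(4-methylpent-3-en-1-yl)hepta-2,4,6-trien-1-yl acetate
Product: 30 (2Z,4E)-6-{(1R,2S,5S,6R,10S)-1,10-dihydroxy-7-[(2Z)-1-hydroxypropan-2-ylidene]-6-(3-hydroxypropyl)-10-methylspiro[4.5]decan-2-yl}-2-(4-methylpent-3-en-1-yl)hepta-2,4,6-trien-1-yl acetate
Conditions: HF·pyridine, pyridine, THF, 0 °C → rt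
Reagents that add atoms: none
Why: Buffered fluoride cleaves the four silyl ethers and should leave the acetate, the triene and the tetrasubstituted alkene untouched.

Step 22
Reactants: 30 (2Z,4E)-6-{(1R,2S,5S,6R,10S)-1,10-dihydroxy-7-[(2Z)-1-hydroxypropan-2-ylidene]-6-(3-hydroxypropyl)-10-methylspiro[4.5]decan-2-yl}-2-(4-methylpent-3-en-1-yl)hepta-2,4,6-trien-1-yl acetate
Product: 31 (2Z,4E)-6-{(1R,2S,5S,6R,10S)-1,10-dihydroxy-6-(3-hydroxypropyl)-10-methyl-7-[(2Z)-1-oxopropan-2-ylidene]spiro[4.5]decan-2-yl}-2-(4-methylpent-3-en-1-yl)hepta-2,4,6-trien-1-yl acetate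
Conditions: MnO2, CH2Cl2, rt
Reagents that add atoms: none
Why: Chemoselective oxidation of the only free allylic alcohol to the enal; the saturated primary, secondary and tertiary alcohols are not oxidised and the alkene geometry is kept.

Compound list
1 | 2-methylcyclohex-2-en-1-one | CC1=CCCCC1=O | starting material
2 | (1S)-1,2-dimethylcyclohex-2-en-1-ol | C[C@]1(O)CCCC=C1C | intermediate
3 | triethyl{[(1S)-1,2-dimethylcyclohex-2-en-1-yl]oxy}silane | C[C@]1(O[Si](CC)(CC)CC)CCCC=C1C | intermediate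
4 | (3S)-3-methyl-2-methylidene-3-(triethylsilyloxy)cyclohexyl hydroperoxide (both C1 epimers; not isolated) | C[C@]1(O[Si](CC)(CC)CC)CCCC(OO)C1=C | intermediate
5 | (3S)-3-methyl-2-methylidene-3-(triethylsilyloxy)cyclohexan-1-one | C[C@]1(O[Si](CC)(CC)CC)CCCC(=O)C1=C | intermediate
6 | (2R)-but-3-yn-2-ol | C[C@@H](O)C#C | starting material
7 | (2R,3E)-4-(4,4,5,5-tetramethyl-1,3,2-dioxaborolan-2-yl)but-3-en-2-ol | C[C@@H](O)/C=C/B1OC(C)(C)C(C)(C)O1 | intermediate
8 | (1R)-1-[(1R,2R)-2-(4,4,5,5-tetramethyl-1,3,2-dioxaborolan-2-yl)cyclopropyl]ethan-1-ol | C[C@@H](O)[C@@H]1C[C@H]1B2OC(C)(C)C(C)(C)O2 | intermediate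
9 | 2-{(1R,2R)-2-[(1R)-1-(benzyloxy)ethyl]cyclopropyl}-4,4,5,5-tetramethyl-1,3,2-dioxaborolane | C[C@@H](OCc1ccccc1)[C@@H]2C[C@H]2B3OC(C)(C)C(C)(C)O3 | intermediate
10 | (1R,2R)-2-[(1R)-1-(benzyloxy)ethyl]cyclopropan-1-ol | C[C@@H](OCc1ccccc1)[C@@H]2C[C@H]2O | intermediate
11 | ethyl[(2S,3R)-3-(benzyloxy)-2-formylbutyl]zinc (zinc homoenolate; not isolated) | CC[Zn]C[C@H](C=O)[C@@H](C)OCc1ccccc1 | intermediate
12 | ethylzinc (6S)-2-[(3S,4R)-4-(benzyloxy)-3-formylpentyl]-6-methyl-6-(triethylsilyloxy)cyclohex-1-en-1-olate (zinc enolate; not isolated) | CC[Zn]OC1=C(CC[C@H](C=O)[C@@H](C)OCc2ccccc2)[C@@](C)(O[Si](CC)(CC)CC)CCC1 | intermediate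
13 | (1R,2R,5S,10S)-2-[(1R)-1-(benzyloxy)ethyl]-1-hydroxy-10-methyl-10-(triethylsilyloxy)spiro[4.5]decan-6-one | C[C@@H](OCc1ccccc1)[C@@H]2CC[C@]3(C(=O)CCC[C@]3(C)O[Si](CC)(CC)CC)[C@@H]2O | intermediate
14 | (1R,2S,5S,10S)-2-[(1R)-1-(benzyloxy)ethyl]-10-methyl-1,10-bis(triethylsilyloxy)spiro[4.5]decan-6-one | C[C@@H](OCc1ccccc1)[C@@H]2CC[C@]3(C(=O)CCC[C@]3(C)O[Si](CC)(CC)CC)[C@@H]2O[Si](CC)(CC)CC | intermediate
15 | (1R,2S,5S,10S)-2-[(1R)-1-(benzyloxy)ethyl]-7-[1-(dimethylamino)ethylidene]-10-methyl-1,10-bis(triethylsilyloxy)spiro[4.5]decan-6-one | C[C@@H](OCc1ccccc1)[C@@H]2CC[C@]3(C(=O)C(=C(C)N(C)C)CC[C@]3(C)O[Si](CC)(CC)CC)[C@@H]2O[Si](CC)(CC)CC | intermediate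
16 | 6-hydroxy-6-[3-(tert-butyldimethylsilyloxy)propyl] adduct of 15 (C6 epimers; formed as its metal alkoxide; not isolated) | C[C@@H](OCc1ccccc1)[C@@H]2CC[C@]3(C(O)(CCCO[Si](C)(C)C(C)(C)C)C(=C(C)N(C)C)CC[C@]3(C)O[Si](CC)(CC)CC)[C@@H]2O[Si](CC)(CC)CC | intermediate
17 | 1-{(1R,2S,5S,10S)-2-[(1R)-1-(benzyloxy)ethyl]-6-[3-(tert-butyldimethylsilyloxy)propyl]-10-methyl-1,10-bis(triethylsilyloxy)spiro[4.5]dec-6-en-7-yl}ethan-1-one | C[C@@H](OCc1ccccc1)[C@@H]2CC[C@]3(C(CCCO[Si](C)(C)C(C)(C)C)=C(C(C)=O)CC[C@]3(C)O[Si](CC)(CC)CC)[C@@H]2O[Si](CC)(CC)CC | intermediate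
18 | dilithium (Z)-enolate alkoxide from reduction and debenzylation of 17 (not isolated) | C[C@@H](O[Li])[C@@H]1CC[C@]2([C@H](CCCO[Si](C)(C)C(C)(C)C)/C(=C(/C)O[Li])CC[C@]2(C)O[Si](CC)(CC)CC)[C@@H]1O[Si](CC)(CC)CC | intermediate
19 | (1Z)-1-{(1R,2S,5S,6R,10S)-6-[3-(tert-butyldimethylsilyloxy)propyl]-2-[(1R)-1-hydroxyethyl]-10-methyl-1,10-bis(triethylsilyloxy)spiro[4.5]decan-7-ylidene}ethyl trifluoromethanesulfonate | C[C@@H](O)[C@@H]1CC[C@]2([C@H](CCCO[Si](C)(C)C(C)(C)C)/C(=C(/C)OS(=O)(=O)C(F)(F)F)CC[C@]2(C)O[Si](CC)(CC)CC)[C@@H]1O[Si](CC)(CC)CC | intermediate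
20 | (2Z)-2-{(1R,2S,5S,6R,10S)-6-[3-(tert-butyldimethylsilyloxy)propyl]-2-[(1R)-1-hydroxyethyl]-10-methyl-1,10-bis(triethylsilyloxy)spiro[4.5]decan-7-ylidene}propan-1-ol | C[C@@H](O)[C@@H]1CC[C@]2([C@H](CCCO[Si](C)(C)C(C)(C)C)/C(=C(/C)CO)CC[C@]2(C)O[Si](CC)(CC)CC)[C@@H]1O[Si](CC)(CC)CC | intermediate
21 | (1R)-1-{(1R,2S,5S,6R,10S)-6-[3-(tert-butyldimethylsilyloxy)propyl]-7-[(2Z)-1-(tert-butyldimethylsilyloxy)propan-2-ylidene]-10-methyl-1,10-bis(triethylsilyloxy)spiro[4.5]decan-2-yl}ethan-1-ol | C[C@@H](O)[C@@H]1CC[C@]2([C@H](CCCO[Si](C)(C)C(C)(C)C)/C(=C(/C)CO[Si](C)(C)C(C)(C)C)CC[C@]2(C)O[Si](CC)(CC)CC)[C@@H]1O[Si](CC)(CC)CC | intermediate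
22 | 1-{(1R,2R,5S,6R,10S)-6-[3-(tert-butyldimethylsilyloxy)propyl]-7-[(2Z)-1-(tert-butyldimethylsilyloxy)propan-2-ylidene]-10-methyl-1,10-bis(triethylsilyloxy)spiro[4.5]decan-2-yl}ethan-1-one | CC(=O)[C@@H]1CC[C@]2([C@H](CCCO[Si](C)(C)C(C)(C)C)/C(=C(/C)CO[Si](C)(C)C(C)(C)C)CC[C@]2(C)O[Si](CC)(CC)CC)[C@@H]1O[Si](CC)(CC)CC | intermediate
23 | 1-{(1R,2R,5S,6R,10S)-6-[3-(tert-butyldimethylsilyloxy)propyl]-7-[(2Z)-1-(tert-butyldimethylsilyloxy)propan-2-ylidene]-10-methyl-1,10-bis(triethylsilyloxy)spiro[4.5]decan-2-yl}ethenyl trifluoromethanesulfonate | C=C(OS(=O)(=O)C(F)(F)F)[C@@H]1CC[C@]2([C@H](CCCO[Si](C)(C)C(C)(C)C)/C(=C(/C)CO[Si](C)(C)C(C)(C)C)CC[C@]2(C)O[Si](CC)(CC)CC)[C@@H]1O[Si](CC)(CC)CC | intermediate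
24 | prop-2-yn-1-ol | C#CCO | starting material
25 | (Z)-alkenylmagnesium bromide alkoxide from carbomagnesiation of 24 (not isolated) | Br[Mg]/C=C(/CCC=C(C)C)CO[Mg]Br | intermediate
26 | (2Z)-3-iodo-2-(4-methylpent-3-en-1-yl)prop-2-en-1-ol | I/C=C(/CCC=C(C)C)CO | intermediate
27 | (2Z)-3-iodo-2-(4-methylpent-3-en-1-yl)prop-2-en-1-yl acetate | I/C=C(/CCC=C(C)C)COC(C)=O | intermediate
28 | (2Z,4E)-2-(4-methylpent-3-en-1-yl)-5-(tributylstannyl)penta-2,4-dien-1-yl acetate | CCCC[Sn](CCCC)(CCCC)/C=C/C=C(/CCC=C(C)C)COC(C)=O | intermediate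
29 | (2Z,4E)-6-{(1R,2S,5S,6R,10S)-6-[3-(tert-butyldimethylsilyloxy)propyl]-7-[(2Z)-1-(tert-butyldimethylsilyloxy)propan-2-ylidene]-10-methyl-1,10-bis(triethylsilyloxy)spiro[4.5]decan-2-yl}-2-(4-methylpent-3-en-1-yl)hepta-2,4,6-trien-1-yl acetate | C=C(/C=C/C=C(/CCC=C(C)C)COC(C)=O)[C@@H]1CC[C@]2([C@H](CCCO[Si](C)(C)C(C)(C)C)/C(=C(/C)CO[Si](C)(C)C(C)(C)C)CC[C@]2(C)O[Si](CC)(CC)CC)[C@@H]1O[Si](CC)(CC)CC | intermediate
30 | (2Z,4E)-6-{(1R,2S,5S,6R,10S)-1,10-dihydroxy-7-[(2Z)-1-hydroxypropan-2-ylidene]-6-(3-hydroxypropyl)-10-methylspiro[4.5]decan-2-yl}-2-(4-methylpent-3-en-1-yl)hepta-2,4,6-trien-1-yl acetate | C=C(/C=C/C=C(/CCC=C(C)C)COC(C)=O)[C@@H]1CC[C@]2([C@H](CCCO)/C(=C(/C)CO)CC[C@]2(C)O)[C@@H]1O | intermediate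
31 | (2Z,4E)-6-{(1R,2S,5S,6R,10S)-1,10-dihydroxy-6-(3-hydroxypropyl)-10-methyl-7-[(2Z)-1-oxopropan-2-ylidene]spiro[4.5]decan-2-yl}-2-(4-methylpent-3-en-1-yl)hepta-2,4,6-trien-1-yl acetate | C=C(/C=C/C=C(/CCC=C(C)C)COC(C)=O)[C@@H]1CC[C@]2([C@H](CCCO)/C(=C(/C)C=O)CC[C@]2(C)O)[C@@H]1O | target

Total step count: 22 steps.
Longest linear sequence: 16 steps (steps 4–16 and 20–22).

Steps most likely to fail

Step 8 (proposed new method). The zinc cyclopropoxide may open toward the substituted carbon, or the β-zincio aldehyde may enolise and lose the C2 configuration. The zinc enolate may be protonated or may expel the β-silyloxy group before it closes. The chelate and the C10 centre may also oppose each other and erode facial selectivity at C5. The fallback uses known reactions only and sets out from 10 and 5. Electrophilic mercuration of 10 with Hg(OAc)2 cleaves the least substituted ring bond and gives (2S,3R)-2-[(acetoxymercurio)methyl]-3-(benzyloxy)butanal F1. Bromodemercuration (Br2, pyridine) gives (2S,3R)-3-(benzyloxy)-2-(bromomethyl)butanal F2, and ethylene glycol with pyridinium tosylate gives the bromo dioxolane F3. Its Grignard reagent (Mg, THF) is added to 5 under CuBr·SMe2 catalysis and the magnesium enolate is quenched with Ac2O to give the regiodefined enol acetate F4. Pyridinium tosylate in wet acetone frees the aldehyde and gives the formyl enol acetate F5. K2CO3 in MeOH then cleaves the enol ester, and the enolate released at C5 should close by intramolecular aldol addition to 13, where the route is rejoined.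

Step 12. The radical anion may rotate and lose the enolate geometry, C6 may be protonated from the wrong face, the ketone may be over-reduced, or the side-chain alkoxide may be triflated. The fallback sets out from 17. Wittig methoxymethylenation (Ph3P=CHOMe from the phosphonium chloride and KN(SiMe3)2) gives the methyl dienol ether F6. Mild hydrolysis with aqueous oxalic acid protonates C6 and gives the conjugated benzyl-protected enal F7 under thermodynamic control of C6 and of the alkene geometry, and the Z isomer is separated. Luche reduction (NaBH4, CeCl3·7H2O) gives the benzyl-protected allylic alcohol F8. Lithium 4,4′-di-tert-butylbiphenylide in THF at −78 °C removes the benzyl group from the lithium alkoxide of F8 and returns the route at diol 20.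

Step 11. The organocerium reagent may deprotonate the vinylogous amide instead of adding to its hindered, deactivated carbonyl, or the transposition may stop at the carbinol. The fallback sets out from 14. LiN(SiMe3)2 and acetaldehyde give the aldol adduct F9. Mesylation and elimination (MsCl, Et3N, then DBU) give the 7-ethylidene ketone F10, whose carbonyl is a true enone and more electrophilic. The same organocerium reagent adds to it to give the tertiary allylic alcohol F11. Oxidative 1,3-transposition with pyridinium chlorochromate (C5H5NH[CrO3Cl], the Babler–Dauben oxidation) then returns the route at enone 17.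

Further compounds
F1 | step 8 | (2S,3R)-2-[(acetoxymercurio)methyl]-3-(benzyloxy)butanal | CC(=O)O[Hg]C[C@H](C=O)[C@@H](C)OCc1ccccc1
F2 | step 8 | (2S,3R)-3-(benzyloxy)-2-(bromomethyl)butanal | BrC[C@H](C=O)[C@@H](C)OCc1ccccc1
F3 | step 8 | 2-[(2S,3R)-3-(benzyloxy)-1-bromobutan-2-yl]-1,3-dioxolane | BrC[C@H](C1OCCO1)[C@@H](C)OCc1ccccc1
F4 | step 8 | (6S)-2-[(3S,4R)-4-(benzyloxy)-3-(1,3-dioxolan-2-yl)pentyl]-6-methyl-6-(triethylsilyloxy)cyclohex-1-en-1-yl acetate | CC(=O)OC1=C(CC[C@H](C2OCCO2)[C@@H](C)OCc2ccccc2)[C@@](C)(O[Si](CC)(CC)CC)CCC1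
F5 | step 8 | (6S)-2-[(3S,4R)-4-(benzyloxy)-3-formylpentyl]-6-methyl-6-(triethylsilyloxy)cyclohex-1-en-1-yl acetate | CC(=O)OC1=C(CC[C@H](C=O)[C@@H](C)OCc2ccccc2)[C@@](C)(O[Si](CC)(CC)CC)CCC1
F6 | step 12 | methyl dienol ether of 17: 7-(1-methoxyprop-1-en-2-yl) analogue (enol ether E/Z mixture) | C[C@@H](OCc1ccccc1)[C@@H]2CC[C@]3(C(CCCO[Si](C)(C)C(C)(C)C)=C(C(C)=COC)CC[C@]3(C)O[Si](CC)(CC)CC)[C@@H]2O[Si](CC)(CC)CC
F7 | step 12 | (2Z)-2-{(1R,2S,5S,6R,10S)-2-[(1R)-1-(benzyloxy)ethyl]-6-[3-(tert-butyldimethylsilyloxy)propyl]-10-methyl-1,10-bis(triethylsilyloxy)spiro[4.5]decan-7-ylidene}propanal | C[C@@H](OCc1ccccc1)[C@@H]2CC[C@]3([C@H](CCCO[Si](C)(C)C(C)(C)C)/C(=C(/C)C=O)CC[C@]3(C)O[Si](CC)(CC)CC)[C@@H]2O[Si](CC)(CC)CC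
F8 | step 12 | (2Z)-2-{(1R,2S,5S,6R,10S)-2-[(1R)-1-(benzyloxy)ethyl]-6-[3-(tert-butyldimethylsilyloxy)propyl]-10-methyl-1,10-bis(triethylsilyloxy)spiro[4.5]decan-7-ylidene}propan-1-ol | C[C@@H](OCc1ccccc1)[C@@H]2CC[C@]3([C@H](CCCO[Si](C)(C)C(C)(C)C)/C(=C(/C)CO)CC[C@]3(C)O[Si](CC)(CC)CC)[C@@H]2O[Si](CC)(CC)CC
F9 | step 11 | 7-(1-hydroxyethyl) aldol adduct of 14 (mixture at the two new centres) | C[C@@H](OCc1ccccc1)[C@@H]2CC[C@]3(C(=O)C(C(C)O)CC[C@]3(C)O[Si](CC)(CC)CC)[C@@H]2O[Si](CC)(CC)CC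
F10 | step 11 | 7-ethylidene derivative of 14 | C[C@@H](OCc1ccccc1)[C@@H]2CC[C@]3(C(=O)C(=CC)CC[C@]3(C)O[Si](CC)(CC)CC)[C@@H]2O[Si](CC)(CC)CC
F11 | step 11 | 7-ethylidene-6-[3-(tert-butyldimethylsilyloxy)propyl]spiro[4.5]decan-6-ol derived from F10 (C6 epimers) | C[C@@H](OCc1ccccc1)[C@@H]2CC[C@]3(C(O)(CCCO[Si](C)(C)C(C)(C)C)C(=CC)CC[C@]3(C)O[Si](CC)(CC)CC)[C@@H]2O[Si](CC)(CC)CC
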